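(The constants were chosen freely; the flask was simulated.)

I wanted to know which way of charging gave the most target at the end.

    partner + free catalyst → catalyst intermediate A (k1 = 2.8 × 10⁵ /M/s)
    substrate + catalyst intermediate A → catalyst intermediate B (k2 = 1.3 × 10⁵ /M/s)
    catalyst intermediate B → free catalyst + target (k3 = 220 /s)
    partner → decomposed reagent (k4 = 0.032 /s)
    free catalyst + impurity → spent catalyst (k5 = 4.8 × 10⁶ /M/s)

| setting | Wednesday's | Monday's | Friday's | Saturday's |
|---|---|---|---|---|
| substrate | 0.20 mM | 0.20 mM (fed, over 20 s) | 0.20 mM | 0.20 mM |
| partner | 1.05 equiv | 1.05 equiv | 1.05 equiv (fed, over 20 s) | 1.05 equiv (in portions, 5, over 20 s) |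
| free catalyst | 0.21 mol% | 0.21 mol% | 0.21 mol% | 0.21 mol% |
| impurity | 0.48 µM | 0.48 µM | 0.48 µM | 0.48 µM |
| time | 30 s | 30 s | 30 s | 30 s |
| remark | everything together at the start | all else is in the flask from the start; the feed brings no volume worth counting | all else is in the flask from the start; the feed brings no volume worth counting | first portion at the start, last at 20 s |

- the best flask by amount of target, in percent of the substrate charged; "all alike" if 1.5 percentage points covers them all (Wednesday's / Monday's / Friday's / Saturday's / all alike)
- amount of target at the end, in percent of the substrate charged, Wednesday's
- amount of target at the end, in percent of the substrate charged, Monday's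
- amount of target at the end, in percent of the substrate charged, Friday's
- amount of target at the end, in percent of the substrate charged, Saturday's

I reckoned on free catalyst. Every round of the catalyst passes through it, and there it has two ways out: partner takes it on at a pseudo-first-order rate of 58.8 /s at the full charge, or impurity kills it at 2.30 /s at the start. My reckoning rested on these two rates. At those rates partner won 25.6 catches for each one of impurity, and each catch by partner meant one target, each catch by impurity one catalyst lost. The level of free catalyst cancelled in that ratio, and so did substrate and the later steps.

But the impurity rate falls as impurity is used. Impurity, at 0.48 µM, was more than the catalyst charge of 0.420 µM, so losing the whole catalyst took it down to 0.0600 µM. Adding up the ratio over that fall with c_partner held steady, I reckoned target made as c_partner times the partner constant over the impurity constant times the natural log of impurity before over impurity after. The two constants and the charges of impurity and catalyst make one number, the yield per partner, the target made per unit of c_partner while the catalyst dies, w = 0.121. With partner held at its charge, I reckoned 12.7 % of the substrate for Wednesday's, and partner decays meanwhile, so I took that as an upper figure. With no substrate in w, I expected Monday's near Wednesday's. Saturday's, with a first portion of partner of 0.0420 mM, and Friday's, starting from no partner, I put lower.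

The forecast named Wednesday's as best, with 10 % there, 8 % for Monday's, 1.6 % for Friday's and 2.8 % for Saturday's, holding that “the turnovers it manages scale with how much partner is present”.

Wednesday's gave 10.1 %, Monday's 8.46 %, Friday's 1.42 % and Saturday's 2.82 %, so Wednesday's was best, with spent catalyst at 99.6 % of the catalyst charged. Read through w, Wednesday's target corresponds to a partner level of 0.166 mM while the catalyst died, below the charge of 0.210 mM. In Monday's, the mean c_partner over the first 20 s was 0.148 mM, and w turns that into 8.95 % of the substrate, where the flask held 8.46 %.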